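**Plan**

Numbering used throughout: carbocycle C1–C14 with C1(iPr)=C2–C3=C4(Me), C5/C6 CH2, C7 CH–OAc, C8 C(Me)–O, C9/C10 CH2, C11 CH–O, C12 C(Me)OH, C13/C14 CH2; the oxolane is O, C8–C11.
Enabling feature: only two CH2 groups (C5, C6) separate carbinol carbon C7 from the methyl-bearing diene end C4. They are stored as a vinyl substituent on C7 and unmasked as a C5 alkylborane, while C4 is held as the (E)-alkenyl iodide of a preformed (E,E)-diene.
Cuts, in retrosynthetic order: C7 O-acetyl; C4–C5 (14-membered ring); C12–CH3 and C13–C14 (Grignard addition, enolate allylation), giving an oxolane methyl ketone and an iodo-dienyl bromide; the oxolane C11–O bond and the C5=C6 vinyl group lead back to geraniol, the iodo-diene to propargyl alcohol, iPrMgCl and propyne.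
Forward order: oxolane ring (step 5), chain joined at C13–C14 (step 11), C12 methyl (step 12), carbocycle closed last (step 13), then desilylation and acetylation.
Stereochemistry: C8 and C7 from the first Sharpless epoxidation (C7 inverted by Payne rearrangement); C11 from the second Sharpless epoxidation followed by invertive 5-exo opening; C12 from chelation-controlled MeMgBr addition; C1=C2 from anti-carbomagnesiation; C3=C4 from syn-hydrozirconation.

Key step: step 13

Remark: compound 3 is drawn as the free alcohol although it exists in the flask as its lithium alkoxide; the metalated intermediates 12, 16 and 19 are drawn as covalent formulas.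

**Route**

Step 1
Reactants: 1 geraniol
Product: 2 [(2S,3S)-3-methyl-3-(4-methylpent-3-en-1-yl)oxiran-2-yl]methanol
Conditions: Ti(OiPr)4 (5 mol%), L-(+)-diethyl tartrate (6 mol%), t-BuOOH, 4 Å MS, CH2Cl2, −20 °C
Reagents that add atoms: tert-butyl hydroperoxide, CC(C)(C)OO
Why: Sharpless asymmetric epoxidation of an (E)-trisubstituted allylic alcohol, in which the titanium–L-(+)-tartrate catalyst delivers oxygen to one alkene face under reagent control, setting C8 as S (kept to the end) and placing on C7 the epoxide oxygen that step 2 inverts.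

Step 2
Reactants: 2 [(2S,3S)-3-methyl-3-(4-methylpent-3-en-1-yl)oxiran-2-yl]methanol
Product: 4 (3R,4S)-4,8-dimethylnona-1,7-diene-3,4-diol, via terminal epoxide 3 (not isolated)
Conditions: Me3S+ I− (4 equiv), n-BuLi (3.9 equiv), THF, −10 °C; then 2, −10 °C → rt
Reagents that add atoms: trimethylsulfonium iodide, C[S+](C)C.[I-]
Why: Tandem Payne rearrangement and sulfonium-ylide homologation of a 2,3-epoxy alcohol, in which the C6 alkoxide opens the epoxide at C7 with SN2 inversion (C8–O untouched) to give 3, dimethylsulfonium methylide attacks only the unhindered CH2 of 3, and loss of Me2S leaves the (7R)-carbinol carrying the new C6=C5 vinyl group next to the (8S)-tertiary alcohol.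

Step 3
Reactants: 4 (3R,4S)-4,8-dimethylnona-1,7-diene-3,4-diol
Product: 5 (3R,4S)-3-[(tert-butyldimethylsilyl)oxy]-4,8-dimethylnona-1,7-dien-4-ol
Conditions: TBSCl (1.2 equiv), imidazole, DMAP (cat.), DMF, rt
Reagents that add atoms: tert-butyldimethylsilyl chloride, CC(C)(C)[Si](C)(C)Cl
Why: Silyl ether formation with TBSCl/imidazole, which should distinguish the secondary allylic C7 hydroxyl from the tertiary C8 hydroxyl on steric grounds and touches no stereocentre.

Step 4
Reactants: 5 (3R,4S)-3-[(tert-butyldimethylsilyl)oxy]-4,8-dimethylnona-1,7-dien-4-ol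
Product: 6 (2E,6S,7R)-7-[(tert-butyldimethylsilyl)oxy]-2,6-dimethylnona-2,8-diene-1,6-diol
Conditions: SeO2 (0.2 equiv), t-BuOOH (3 equiv), salicylic acid (cat.), CH2Cl2, 0 °C → rt
Reagents that add atoms: tert-butyl hydroperoxide, CC(C)(C)OO
Why: SeO2-catalysed allylic oxidation (ene reaction, then [2,3]-sigmatropic shift) should hydroxylate the (E)-methyl group of the electron-rich trisubstituted alkene and leave the deactivated vinyl group alone, with the E geometry following from the sigmatropic step and no stereocentre formed.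

Step 5
Reactants: 6 (2E,6S,7R)-7-[(tert-butyldimethylsilyl)oxy]-2,6-dimethylnona-2,8-diene-1,6-diol
Product: 8 (2S)-2-[(2R,5S)-5-{(1R)-1-[(tert-butyldimethylsilyl)oxy]prop-2-en-1-yl}-5-methyloxolan-2-yl]propane-1,2-diol, via epoxy alcohol 7 (not isolated)
Conditions: Ti(OiPr)4 (10 mol%), L-(+)-diethyl tartrate (12 mol%), t-BuOOH (2 equiv), 4 Å MS, CH2Cl2, −20 °C; then CSA (0.3 equiv), −20 °C → rt
Reagents that add atoms: tert-butyl hydroperoxide, CC(C)(C)OO
Why: Sharpless asymmetric epoxidation of the new allylic alcohol should give the (11S,12S)-epoxide 7 under reagent control, and acid then drives a 5-exo-tet opening by the tertiary C8 hydroxyl at C11 with inversion, so that C11 becomes R in a 2,5-cis oxolane while 6-endo attack at C12 is disfavoured by its electron-withdrawing hydroxymethyl group.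

Step 6
Reactants: 8 (2S)-2-[(2R,5S)-5-{(1R)-1-[(tert-butyldimethylsilyl)oxy]prop-2-en-1-yl}-5-methyloxolan-2-yl]propane-1,2-diol
Product: 9 1-[(2R,5S)-5-{(1R)-1-[(tert-butyldimethylsilyl)oxy]prop-2-en-1-yl}-5-methyloxolan-2-yl]ethan-1-one
Conditions: NaIO4, THF/H2O, 0 °C → rt
Reagents that add atoms: none
Why: Periodate glycol cleavage (Malaprade reaction) of the tertiary/primary 1,2-diol removes the hydroxymethyl carbon as formaldehyde and unveils the C12 methyl ketone under neutral conditions that should not epimerise the α-oxygenated C11 centre or affect the vinyl group and silyl ether.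

Step 7
Reactants: 10 prop-2-yn-1-ol, 11 isopropylmagnesium chloride
Product: 13 (2Z)-3-iodo-2-(propan-2-yl)prop-2-en-1-ol, via alkenylmagnesium alkoxide 12 (not isolated)
Conditions: iPrMgCl (3 equiv), CuI (10 mol%), THF, −10 °C → rt; then I2, −78 → 0 °C
Reagents that add atoms: iodine, II
Why: Copper-catalysed anti-carbomagnesiation of a propargylic alkoxide puts the isopropyl group on the internal alkyne carbon (future C1) and magnesium on the terminal carbon cis to the CH2O group within a five-membered chelate, so that iodinolysis with retention gives the alkenyl iodide with iodine (the future C3 site) cis to the future C14, as the C1=C2 geometry requires.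

Step 8
Reactants: 13 (2Z)-3-iodo-2-(propan-2-yl)prop-2-en-1-ol, 14 propyne
Product: 15 (2Z)-2-(propan-2-yl)hex-2-en-4-yn-1-ol
Conditions: PdCl2(PPh3)2 (3 mol%), CuI (6 mol%), Et3N, THF, propyne (excess), 0 °C → rt
Reagents that add atoms: none
Why: Sonogashira coupling of an alkenyl iodide with a terminal alkyne proceeds with retention of alkene geometry, tolerates the free hydroxyl and installs C3, C4 and the C4 methyl group.

Step 9
Reactants: 15 (2Z)-2-(propan-2-yl)hex-2-en-4-yn-1-ol
Product: 17 (2Z,4E)-5-iodo-2-(propan-2-yl)hexa-2,4-dien-1-ol, via alkenylzirconocene chloride 16 (not isolated)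
Conditions: Cp2Zr(H)Cl (2.5 equiv), THF, rt → 40 °C; then I2, 0 °C
Reagents that add atoms: iodine, II
Why: Hydrozirconation–iodination, in which the first equivalent of Cp2Zr(H)Cl is consumed by the hydroxyl, syn addition of Zr–H then places zirconium on the less hindered methyl-bearing carbon C4 (excess reagent equilibrates regioisomers toward this position and the trisubstituted alkene is inert), and iodinolysis with retention gives the (E)-iodide with iodine trans to C2.

Step 10
Reactants: 17 (2Z,4E)-5-iodo-2-(propan-2-yl)hexa-2,4-dien-1-ol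
Product: 18 (2Z,4E)-1-bromo-5-iodo-2-(propan-2-yl)hexa-2,4-diene
Conditions: CBr4, PPh3, CH2Cl2, −20 → 0 °C; used at once
Reagents that add atoms: carbon tetrabromide, BrC(Br)(Br)Br
Why: Appel bromination converts the primary allylic alcohol into the bromide by SN2 displacement of an oxyphosphonium ion under neutral, cold conditions, which should avoid allylic transposition and leave both alkene geometries and the alkenyl iodide untouched.

Step 11
Reactants: 9 1-[(2R,5S)-5-{(1R)-1-[(tert-butyldimethylsilyl)oxy]prop-2-en-1-yl}-5-methyloxolan-2-yl]ethan-1-one, 18 (2Z,4E)-1-bromo-5-iodo-2-(propan-2-yl)hexa-2,4-diene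
Product: 20 (4E,6E)-1-[(2R,5S)-5-{(1R)-1-[(tert-butyldimethylsilyl)oxy]prop-2-en-1-yl}-5-methyloxolan-2-yl]-7-iodo-4-(propan-2-yl)octa-4,6-dien-1-one, via lithium enolate 19 (not isolated)
Conditions: LiN(iPr)2 (1.05 equiv), THF, −78 °C; then 18 (1.3 equiv), DMPU, −78 → −30 °C
Reagents that add atoms: none
Why: Kinetic enolate alkylation, in which LiN(iPr)2 removes a methyl proton of 9 in preference to the hindered α-alkoxy methine at C11 and SN2 attack of enolate 19 on the primary allylic bromide forms C13–C14 without touching C11, the alkenyl iodide or the alkene geometries.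

Step 12
Reactants: 20 (4E,6E)-1-[(2R,5S)-5-{(1R)-1-[(tert-butyldimethylsilyl)oxy]prop-2-en-1-yl}-5-methyloxolan-2-yl]-7-iodo-4-(propan-2-yl)octa-4,6-dien-1-one
Product: 21 (2S,5E,7E)-2-[(2R,5S)-5-{(1R)-1-[(tert-butyldimethylsilyl)oxy]prop-2-en-1-yl}-5-methyloxolan-2-yl]-8-iodo-5-(propan-2-yl)nona-5,7-dien-2-ol
Conditions: MeMgBr (3 equiv), Et2O/CH2Cl2, −78 °C
Reagents that add atoms: methylmagnesium bromide, C[Mg]Br
Why: Cram-chelate-controlled Grignard addition to an α-alkoxy ketone, in which magnesium bridges the carbonyl and oxolane oxygens in a weakly coordinating solvent and the methyl group adds to the carbonyl face flanked by the C11 hydrogen and not by ring carbon C10, setting C12 as S, while the alkenyl iodide should not exchange with MeMgBr at −78 °C.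

Step 13
Reactants: 21 (2S,5E,7E)-2-[(2R,5S)-5-{(1R)-1-[(tert-butyldimethylsilyl)oxy]prop-2-en-1-yl}-5-methyloxolan-2-yl]-8-iodo-5-(propan-2-yl)nona-5,7-dien-2-ol
Product: 23 (1E,3E,7R,8S,11R,12S)-7-[(tert-butyldimethylsilyl)oxy]-8,11-epoxy-1-isopropyl-4,8,12-trimethylcyclotetradeca-1,3-dien-12-ol (plan numbering), via B-alkyl-9-BBN adduct 22 (not isolated)
Conditions: 9-BBN (3 equiv), THF, 0 °C → rt; then H2O; syringe-pump addition to PdCl2(dppf) (20 mol%), AsPh3 (40 mol%), Cs2CO3 (4 equiv), DMF/THF/H2O, 50 °C, final ca. 1 mM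
Reagents that add atoms: none
Why: 9-BBN should add only to the monosubstituted C5=C6 vinyl group, with boron going to terminal C5 to give 22. Oxidative addition of the C4–I bond to zerovalent palladium (generated from PdCl2(dppf)) occurs with retention of the C3=C4 geometry; the borane, turned into a hydroxyborate by aqueous Cs2CO3, hands its primary C5 alkyl group to the divalent alkenylpalladium iodide, and reductive elimination joins C4 to C5, a B-alkyl Suzuki–Miyaura macrocyclisation. The carbocycle is closed end to end: transmetalation gives a 15-membered palladacycle that contracts to the 14-membered ring on reductive elimination, and slow addition at about 1 mM favours this over chain growth. No stereocentre is created or endangered, since C7 is two bonds from the new bond and both diene geometries are already in place. Three selectivities are needed (boron only at C5, cyclisation and not oligomerisation, unchanged diene geometry) and they rest on the steric demand of 9-BBN toward the iodo-diene, on dilution, and on the stereoretentive elementary steps at palladium; the free C12 hydroxyl is tolerated because any O-borinate is hydrolysed by the aqueous base.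

Step 14
Reactants: 23 (1E,3E,7R,8S,11R,12S)-7-[(tert-butyldimethylsilyl)oxy]-8,11-epoxy-1-isopropyl-4,8,12-trimethylcyclotetradeca-1,3-dien-12-ol
Product: 24 (1E,3E,7R,8S,11R,12S)-8,11-epoxy-1-isopropyl-4,8,12-trimethylcyclotetradeca-1,3-diene-7,12-diol (plan numbering)
Conditions: Bu4NF, THF, rt → 45 °C
Reagents that add atoms: none
Why: Fluoride-induced silyl ether cleavage (Si–F bond formation) frees the C7 hydroxyl, with gentle warming allowed for the hindered site and no other fluoride-labile group present.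

Step 15
Reactants: 24 (1E,3E,7R,8S,11R,12S)-8,11-epoxy-1-isopropyl-4,8,12-trimethylcyclotetradeca-1,3-diene-7,12-diol
Product: 25 (1E,3E,7R,8S,11R,12S)-8,11-epoxy-12-hydroxy-1-isopropyl-4,8,12-trimethylcyclotetradeca-1,3-dien-7-yl acetate (plan numbering), CNP0199953.2
Conditions: Ac2O, pyridine, DMAP (cat.), CH2Cl2, rt
Reagents that add atoms: acetic anhydride, CC(=O)OC(C)=O
Why: Nucleophile-catalysed acylation (DMAP/Ac2O) should esterify the secondary C7 hydroxyl while the tertiary C12 hydroxyl is too hindered to react, giving the target with all four stereocentres and both alkene geometries unchanged.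

**Compound list**

1 | geraniol, (2E)-3,7-dimethylocta-2,6-dien-1-ol | CC(C)=CCC/C(C)=C/CO | starting material
2 | [(2S,3S)-3-methyl-3-(4-methylpent-3-en-1-yl)oxiran-2-yl]methanol | OC[C@@H]1O[C@@]1(C)CCC=C(C)C | intermediate
3 | (2S)-6-methyl-2-[(2R)-oxiran-2-yl]hept-5-en-2-ol (present as lithium alkoxide, not isolated) | C1O[C@H]1[C@@](C)(O)CCC=C(C)C | intermediate
4 | (3R,4S)-4,8-dimethylnona-1,7-diene-3,4-diol | C=C[C@@H](O)[C@@](C)(O)CCC=C(C)C | intermediate
5 | (3R,4S)-3-[(tert-butyldimethylsilyl)oxy]-4,8-dimethylnona-1,7-dien-4-ol | C=C[C@@H](O[Si](C)(C)C(C)(C)C)[C@@](C)(O)CCC=C(C)C | intermediate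
6 | (2E,6S,7R)-7-[(tert-butyldimethylsilyl)oxy]-2,6-dimethylnona-2,8-diene-1,6-diol | C=C[C@@H](O[Si](C)(C)C(C)(C)C)[C@@](C)(O)CC/C=C(\C)CO | intermediate
7 | (3R,4S)-3-[(tert-butyldimethylsilyl)oxy]-6-[(2S,3S)-3-(hydroxymethyl)-3-methyloxiran-2-yl]-4-methylhex-1-en-4-ol (not isolated) | C=C[C@@H](O[Si](C)(C)C(C)(C)C)[C@@](C)(O)CC[C@@H]1O[C@@]1(C)CO | intermediate
8 | (2S)-2-[(2R,5S)-5-{(1R)-1-[(tert-butyldimethylsilyl)oxy]prop-2-en-1-yl}-5-methyloxolan-2-yl]propane-1,2-diol | C=C[C@@H](O[Si](C)(C)C(C)(C)C)[C@]1(C)CC[C@@H](O1)[C@@](C)(O)CO | intermediate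
9 | 1-[(2R,5S)-5-{(1R)-1-[(tert-butyldimethylsilyl)oxy]prop-2-en-1-yl}-5-methyloxolan-2-yl]ethan-1-one | C=C[C@@H](O[Si](C)(C)C(C)(C)C)[C@]1(C)CC[C@@H](O1)C(C)=O | intermediate
10 | prop-2-yn-1-ol (propargyl alcohol) | C#CCO | starting material
11 | isopropylmagnesium chloride | CC(C)[Mg]Cl | starting material
12 | chloromagnesium (2Z)-3-(chloromagnesio)-2-(propan-2-yl)prop-2-en-1-olate (not isolated) | Cl[Mg]OC/C(C(C)C)=C\[Mg]Cl | intermediate
13 | (2Z)-3-iodo-2-(propan-2-yl)prop-2-en-1-ol | OC/C(C(C)C)=C\I | intermediate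
14 | propyne | CC#C | starting material
15 | (2Z)-2-(propan-2-yl)hex-2-en-4-yn-1-ol | OC/C(C(C)C)=C\C#CC | intermediate
16 | zirconocene chloride alkoxide of (2Z,4E)-5-[chlorobis(cyclopentadienyl)zirconio]-2-(propan-2-yl)hexa-2,4-dien-1-ol (not isolated) | C/C(=C\C=C(/CO[Zr](Cl)(C1C=CC=C1)C1C=CC=C1)C(C)C)[Zr](Cl)(C1C=CC=C1)C1C=CC=C1 | intermediate
17 | (2Z,4E)-5-iodo-2-(propan-2-yl)hexa-2,4-dien-1-ol | OC/C(C(C)C)=C\C=C(/C)I | intermediate
18 | (2Z,4E)-1-bromo-5-iodo-2-(propan-2-yl)hexa-2,4-diene | BrC/C(C(C)C)=C\C=C(/C)I | intermediate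
19 | lithium enolate of 9, lithium 1-[(2R,5S)-5-{(1R)-1-[(tert-butyldimethylsilyl)oxy]prop-2-en-1-yl}-5-methyloxolan-2-yl]ethen-1-olate (not isolated) | C=C[C@@H](O[Si](C)(C)C(C)(C)C)[C@]1(C)CC[C@@H](O1)C(=C)O[Li] | intermediate
20 | (4E,6E)-1-[(2R,5S)-5-{(1R)-1-[(tert-butyldimethylsilyl)oxy]prop-2-en-1-yl}-5-methyloxolan-2-yl]-7-iodo-4-(propan-2-yl)octa-4,6-dien-1-one | C=C[C@@H](O[Si](C)(C)C(C)(C)C)[C@]1(C)CC[C@@H](O1)C(=O)CC/C(C(C)C)=C\C=C(/C)I | intermediate
21 | (2S,5E,7E)-2-[(2R,5S)-5-{(1R)-1-[(tert-butyldimethylsilyl)oxy]prop-2-en-1-yl}-5-methyloxolan-2-yl]-8-iodo-5-(propan-2-yl)nona-5,7-dien-2-ol (seco precursor) | C=C[C@@H](O[Si](C)(C)C(C)(C)C)[C@]1(C)CC[C@@H](O1)[C@@](C)(O)CC/C(C(C)C)=C\C=C(/C)I | intermediate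
22 | B-alkyl-9-BBN adduct of 21, boron on C5 (not isolated) | C1CCC2CCCC1B2CC[C@@H](O[Si](C)(C)C(C)(C)C)[C@]3(C)CC[C@@H](O3)[C@@](C)(O)CC/C(C(C)C)=C\C=C(/C)I | intermediate
23 | (1E,3E,7R,8S,11R,12S)-7-[(tert-butyldimethylsilyl)oxy]-8,11-epoxy-1-isopropyl-4,8,12-trimethylcyclotetradeca-1,3-dien-12-ol (plan numbering) | CC(C)(C)[Si](C)(C)O[C@@H]1CC/C(C)=C/C=C(/C(C)C)CC[C@](C)(O)[C@H]2CC[C@]1(C)O2 | intermediate
24 | (1E,3E,7R,8S,11R,12S)-8,11-epoxy-1-isopropyl-4,8,12-trimethylcyclotetradeca-1,3-diene-7,12-diol (plan numbering) | O[C@@H]1CC/C(C)=C/C=C(/C(C)C)CC[C@](C)(O)[C@H]2CC[C@]1(C)O2 | intermediate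
25 | (1E,3E,7R,8S,11R,12S)-8,11-epoxy-12-hydroxy-1-isopropyl-4,8,12-trimethylcyclotetradeca-1,3-dien-7-yl acetate (plan numbering), CNP0199953.2 | CC(=O)O[C@@H]1CC/C(C)=C/C=C(/C(C)C)CC[C@](C)(O)[C@H]2CC[C@]1(C)O2 | target

**Step count and risks**

Total: 15 steps (oxolane branch 6, iodo-diene branch 4, union and endgame 5). Longest linear sequence: 11 steps from geraniol (steps 1–6 and 11–15).

Steps most likely to fail:

Step 13. Hydroboration of the hindered allylic silyl ether may be slow, and at the palladium stage intermolecular coupling (chain growth) or protodeboronation may outrun ring closure. The fallback sets out from 21 and returns at 24, forming the same C4–C5 bond by an intramolecular Negishi coupling. The borane 22 is oxidised with NaBO3·4H2O to the primary alcohol F5. Iodination of the primary hydroxyl (I2, PPh3, imidazole) gives the diiodide F6, and the tertiary hydroxyl is masked (TMSOTf, 2,6-lutidine) as the trimethylsilyl ether F7. Activated Zn dust in DMA/THF should insert only into the primary C–I bond, the alkenyl iodide being inert to zinc under these conditions, to give the alkylzinc iodide F8. Slow addition of F8 to Pd(PPh3)4 at high dilution closes the ring to the macrocyclic bis-silyl ether F9, and the Bu4NF treatment of step 14 removes both silyl groups to give 24.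

Step 2. Payne equilibration of the lithium alkoxide of a trisubstituted epoxide in THF may be too slow, so that ylide decomposition or direct attack on the internal epoxide takes over. The fallback sets out from 2 and returns at 4 by separating the two events. Aqueous NaOH in t-BuOH effects the Payne rearrangement with hydroxide opening at C6 to give the triol F1. Tosylation of its primary hydroxyl (TsCl, pyridine, 0 °C) gives the monotosylate F2, and K2CO3 in MeOH closes F2 to the terminal epoxide 3, now isolated. The ordinary ylide homologation of this monosubstituted epoxide (Me3S+ I−, n-BuLi, THF) then gives 4.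

Step 11. Proton transfer between product ketone and enolate may cause double alkylation and enolate equilibration toward C11 with epimerisation, and the dienylic bromide may eliminate. The fallback sets out from 9 and returns at 20 through an aza-enolate. Condensation of 9 with 1,1-dimethylhydrazine gives the dimethylhydrazone F3. Its lithium aza-enolate (LiN(iPr)2, THF, −78 °C) does not equilibrate and alkylates once at the less substituted carbon; with 18 it gives the alkylated hydrazone F4. Hydrolysis with aqueous oxalic acid returns ketone 20.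

Further compounds
F1 | step 2 | (2R,3S)-3,7-dimethyloct-6-ene-1,2,3-triol | OC[C@@H](O)[C@@](C)(O)CCC=C(C)C
F2 | step 2 | (2R,3S)-2,3-dihydroxy-3,7-dimethyloct-6-en-1-yl 4-methylbenzenesulfonate | Cc1ccc(cc1)S(=O)(=O)OC[C@@H](O)[C@@](C)(O)CCC=C(C)C
F3 | step 11 | N,N-dimethylhydrazone of ketone 9 | C=C[C@@H](O[Si](C)(C)C(C)(C)C)[C@]1(C)CC[C@@H](O1)/C(C)=N/N(C)C
F4 | step 11 | N,N-dimethylhydrazone of ketone 20 | C=C[C@@H](O[Si](C)(C)C(C)(C)C)[C@]1(C)CC[C@@H](O1)/C(=N/N(C)C)CC/C(C(C)C)=C\C=C(/C)I
F5 | step 13 | C5 primary alcohol from oxidation of 22 | OCC[C@@H](O[Si](C)(C)C(C)(C)C)[C@]1(C)CC[C@@H](O1)[C@@](C)(O)CC/C(C(C)C)=C\C=C(/C)I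
F6 | step 13 | C5 primary iodide with free C12 hydroxyl (diiodide) | ICC[C@@H](O[Si](C)(C)C(C)(C)C)[C@]1(C)CC[C@@H](O1)[C@@](C)(O)CC/C(C(C)C)=C\C=C(/C)I
F7 | step 13 | C12 trimethylsilyl ether of the diiodide | ICC[C@@H](O[Si](C)(C)C(C)(C)C)[C@]1(C)CC[C@@H](O1)[C@@](C)(O[Si](C)(C)C)CC/C(C(C)C)=C\C=C(/C)I
F8 | step 13 | C5 alkylzinc iodide | I[Zn]CC[C@@H](O[Si](C)(C)C(C)(C)C)[C@]1(C)CC[C@@H](O1)[C@@](C)(O[Si](C)(C)C)CC/C(C(C)C)=C\C=C(/C)I
F9 | step 13 | macrocycle with C7 tert-butyldimethylsilyl ether and C12 trimethylsilyl ether | CC(C)(C)[Si](C)(C)O[C@@H]1CC/C(C)=C/C=C(/C(C)C)CC[C@](C)(O[Si](C)(C)C)[C@H]2CC[C@]1(C)O2
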